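**Retrosynthetic overview**
1. The target is read as (3S,3aS,6S,6aR). It is a cis-fused 3,7-dioxabicyclo[3.3.0]octan-2-one with H-3, H-3a, H-6 and H-6a all on the convex face and both aryl groups endo, so it is the kinetic, contra-thermodynamic isomer.
2. Key disconnection: O-5–C-6 of the tetrahydrofuran ring (C-3a, C-4, O-5, C-6, C-6a), with C-6 raised to the ketone level, gives a 3-aroyl-4-(hydroxymethyl)-γ-lactone. The enabling feature is that C-6a lies between the lactone carbonyl C-1 and C-6: it is a stereolabile β-dicarbonyl methine in the precursor, the 5/5 fusion to the lactone ring can only be cis, and only the convex face of the C-6 oxocarbenium ion is open to hydride.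
3. C-6–C-6a: tethered O→C aroyl transfer from the C-4 ester of silyl-protected protocatechuic acid onto the lactone enolate.
4. Lactone ring (C-1, O-2, C-3, C-3a, C-6a): lactol closure and oxidation after cleavage of an allyl group. C-3 and C-3a come from an auxiliary-controlled anti-aldol reaction of silyl-protected syringaldehyde.
5. Ring order: two arenes (purchased), lactone ring (steps 7 and 8), tetrahydrofuran ring (step 10), then buffered desilylation.

Key step: step 10

Remark: target numbering (C-1 lactone C=O, O-2, C-3 syringyl carbon, C-3a, C-4 CH2, O-5, C-6 catechol carbon, C-6a) is used for all intermediates. TBS = tert-butyldimethylsilyl, TES = triethylsilyl, TMS = trimethylsilyl.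

Step 1
Reactants: 1 syringaldehyde (4-hydroxy-3,5-dimethoxybenzaldehyde)
Product: 2 4-(tert-butyldimethylsilyloxy)-3,5-dimethoxybenzaldehyde
Conditions: TBSCl, imidazole, DMF, rt
Reagents that add atoms: TBSCl, CC(C)(C)[Si](C)(C)Cl
Why: Imidazole-promoted silylation of a phenol, chosen because aryl silyl ethers should survive the later base, oxidants and Lewis acid and can be removed at the end with buffered fluoride without epimerising the benzylic C–O centres; no stereocentre is formed.

Step 2
Reactants: 3 (S)-4-benzyloxazolidin-2-one; 4 pent-4-enoyl chloride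
Product: 5 (S)-4-benzyl-3-(pent-4-enoyl)oxazolidin-2-one
Conditions: n-BuLi, THF, −78 °C; then 4, −78 → 0 °C
Reagents that add atoms: none
Why: N-acylation of the lithiated oxazolidinone with an acid chloride is the standard way to load the auxiliary, and its stereocentre is untouched.

Step 3
Reactants: 5 (S)-4-benzyl-3-(pent-4-enoyl)oxazolidin-2-one; 2 4-(tert-butyldimethylsilyloxy)-3,5-dimethoxybenzaldehyde
Product: 7 anti-aldol adduct (4S)-4-benzyl-3-[(2R)-2-{(S)-[4-(TBS-oxy)-3,5-dimethoxyphenyl](hydroxy)methyl}pent-4-enoyl]oxazolidin-2-one, via TMS ether 6 (not isolated)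
Conditions: MgCl2 (cat.), Et3N, TMSCl, EtOAc, rt; then TFA (cat.), MeOH, 0 °C
Reagents that add atoms: TMSCl, C[Si](C)(C)Cl (its Me3Si group is carried only by intermediate 6)
Why: Evans magnesium halide-catalysed direct anti-aldol reaction, in which soft enolisation gives the chelated (Z)-magnesium enolate, the non-enolisable aldehyde adds on the enolate face opposite the benzyl group (sets C-3a) with anti topicity (sets C-3), and TMSCl silylates the aldolate to turn the catalyst over, giving the (2R,3S) relationship that later becomes the cis lactone.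

Step 4
Reactants: 7 anti-aldol adduct
Product: 8 (1S,2S)-2-allyl-1-[4-(TBS-oxy)-3,5-dimethoxyphenyl]propane-1,3-diol
Conditions: LiBH4, THF, MeOH (1 equiv), 0 °C
Reagents that add atoms: none
Why: Reductive removal of the auxiliary, in which LiBH4 attacks the more electrophilic exocyclic imide carbonyl and takes C-4 to the alcohol level without touching C-3 or C-3a, while the auxiliary is recovered.

Step 5
Reactants: 9 3,4-dihydroxybenzoic acid (protocatechuic acid)
Product: 11 3,4-bis(tert-butyldimethylsilyloxy)benzoic acid, via silyl ester 10 (not isolated)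
Conditions: TBSCl (3.5 equiv), imidazole, DMF, rt; then AcOH–THF–H2O, rt
Reagents that add atoms: TBSCl, CC(C)(C)[Si](C)(C)Cl
Why: Exhaustive silylation followed by selective hydrolysis of the far more labile silyl ester should leave both aryl silyl ethers in place; no stereocentre is involved.

Step 6
Reactants: 8 (1S,2S)-diol; 11 3,4-bis(TBS-oxy)benzoic acid
Product: 12 (2S)-2-{(S)-[4-(TBS-oxy)-3,5-dimethoxyphenyl](hydroxy)methyl}pent-4-en-1-yl 3,4-bis(TBS-oxy)benzoate
Conditions: DIC (1.0 equiv), DMAP (cat.), CH2Cl2, −10 → 0 °C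
Reagents that add atoms: none
Why: Steglich esterification, in which the unhindered primary C-4 hydroxyl should react much faster than the secondary benzylic C-3 hydroxyl next to the branched C-3a, so the future C-6 is attached to O-5 without protecting O-2.

Step 7
Reactants: 12 homoallylic alcohol monoester
Product: 14 lactol [(2S,3S)-2-[4-(TBS-oxy)-3,5-dimethoxyphenyl]-5-hydroxyoxolan-3-yl]methyl 3,4-bis(TBS-oxy)benzoate (anomers), via hydroxy aldehyde 13 (not isolated)
Conditions: OsO4 (cat.), NaIO4, 2,6-lutidine, dioxane–H2O, rt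
Reagents that add atoms: OsO4, O=[Os](=O)(=O)=O, with NaIO4, [Na+].[O-]I(=O)(=O)=O (source of the new oxygen at C-1)
Why: Lemieux–Johnson cleavage of the terminal alkene unmasks C-1 as aldehyde 13, which the C-3 hydroxyl traps at once as the five-membered lactol, a neutral closure at C-1 that leaves the C-3–O bond and hence the C-3/C-3a cis relationship intact; the anomeric centre is of no consequence.

Step 8
Reactants: 14 lactol
Product: 15 cis-lactone [(2S,3S)-2-[4-(TBS-oxy)-3,5-dimethoxyphenyl]-5-oxooxolan-3-yl]methyl 3,4-bis(TBS-oxy)benzoate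
Conditions: TPAP (cat.), NMO, 4 Å MS, CH2Cl2, rt
Reagents that add atoms: none
Why: Ley–Griffith oxidation of a lactol to the lactone under neutral conditions removes the anomeric centre and should not touch the silyl ethers, the ester or the electron-rich arenes.

Step 9
Reactants: 15 cis-lactone aroyl ester
Product: 17 β-keto lactone (4S,5S)-3-[3,4-bis(TBS-oxy)benzoyl]-5-[4-(TBS-oxy)-3,5-dimethoxyphenyl]-4-(hydroxymethyl)oxolan-2-one (C-6a epimers equilibrating with enol and hemiketal forms; drawn as the open keto alcohol), via lithium hemiketal alkoxide 16 (not isolated)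
Conditions: LiHMDS (2.3 equiv), THF, −78 → −20 °C; AcOH, −78 °C
Reagents that add atoms: none
Why: Intramolecular Claisen condensation (Dieckmann/Baker–Venkataraman-type O→C acyl transfer), in which deprotonation at C-6a and 5-exo-trig attack on the aroyl C=O held on the same face by the C-4–O-5 tether give adduct 16, whose collapse and a second deprotonation of the β-dicarbonyl drive the transfer; the new centre C-6a is stereolabile and is deliberately left unset.

Step 10
Reactants: 17 β-keto lactone (isomer mixture)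
Product: 20 (3S,3aS,6S,6aR)-6-[3,4-bis(TBS-oxy)phenyl]-3-[4-(TBS-oxy)-3,5-dimethoxyphenyl]tetrahydro-1H,3H-furo[3,4-c]furan-1-one, via hemiketal 18 (not isolated), via oxocarbenium triflate 19 (not isolated)
Conditions: Et3SiH (5 equiv), TMSOTf (0.3 equiv), CH2Cl2, −78 → −40 °C; Et3N quench at −78 °C
Reagents that add atoms: none
Why: Acid-catalysed enolisation interconverts the two C-6a epimers of 17, only the epimer with the aroyl group cis to the C-4 hydroxymethyl arm can add O-5 to the ketone (5-exo-trig) to give the cis-fused hemiketal 18, and loss of the former ketone oxygen gives the aryl-conjugated oxocarbenium ion 19, which Et3SiH reduces irreversibly. The closest known reaction type is the reductive cyclisation of hydroxy ketones, i.e. ionic hydrogenation of cyclic hemiketals with Et3SiH and a silyl triflate or BF3, familiar from C-aryl furanosides and 2-aryl tetrahydrofuran lignans. C-6a is set by ring strain, because a bicyclo[3.3.0] system fused at the fixed centre C-3a can only be cis, so keto epimers, enol, hemiketal anomers and any enol ether formed by reversible proton loss from 19 all drain through one cation (Curtin–Hammett funnel). C-6 is set by hydride attack on the convex face of 19, anti to the C-6a–C-1 bond and away from the concave face that the endo aryl group at C-3 shields further, which puts H-6 cis to H-6a and swings the aryl group endo. The step needs chemoselectivity for C-6 over the benzylic C-3–O-2 bond and kinetic control at C-6: the acyl group on O-2 and the carbonyl next to C-6a destabilise both benzylic cations, while low temperature, substoichiometric acid and a cold amine quench should prevent ring opening of the endo ether to the exo isomer.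

Step 11
Reactants: 20 tris-TBS furofuranone
Product: 21 target, (3S,3aS,6S,6aR)-6-(3,4-dihydroxyphenyl)-3-(4-hydroxy-3,5-dimethoxyphenyl)tetrahydro-1H,3H-furo[3,4-c]furan-1-one
Conditions: TBAF (3.3 equiv), AcOH (3.6 equiv), THF, 0 °C
Reagents that add atoms: none
Why: Fluoride cleavage of aryl silyl ethers, buffered with acetic acid so that no phenoxide para to C-3 or C-6 persists and quinone-methide ring opening (the path to the exo isomers) is avoided; all four stereocentres are retained.

**Compound list**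
1 | syringaldehyde | COc1cc(C=O)cc(OC)c1O | starting material
2 | 4-(TBS-oxy)-3,5-dimethoxybenzaldehyde | COc1cc(C=O)cc(OC)c1O[Si](C)(C)C(C)(C)C | intermediate
3 | (S)-4-benzyloxazolidin-2-one | O=C1OC[C@H](Cc2ccccc2)N1 | starting material
4 | pent-4-enoyl chloride | C=CCCC(=O)Cl | starting material
5 | (S)-4-benzyl-3-(pent-4-enoyl)oxazolidin-2-one | C=CCCC(=O)N1[C@@H](Cc2ccccc2)COC1=O | intermediate
6 | TMS ether of the anti-aldol adduct (2R,3S; not isolated) | COc1cc([C@@H](O[Si](C)(C)C)[C@H](C(=O)N2[C@@H](Cc3ccccc3)COC2=O)CC=C)cc(OC)c1O[Si](C)(C)C(C)(C)C | intermediate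
7 | anti-aldol adduct (2R,3S) | COc1cc([C@@H](O)[C@H](C(=O)N2[C@@H](Cc3ccccc3)COC2=O)CC=C)cc(OC)c1O[Si](C)(C)C(C)(C)C | intermediate
8 | (1S,2S)-2-allyl-1-aryl-propane-1,3-diol | COc1cc([C@@H](O)[C@H](CO)CC=C)cc(OC)c1O[Si](C)(C)C(C)(C)C | intermediate
9 | 3,4-dihydroxybenzoic acid | OC(=O)c1ccc(O)c(O)c1 | starting material
10 | TBS 3,4-bis(TBS-oxy)benzoate (not isolated) | CC(C)(C)[Si](C)(C)OC(=O)c1ccc(O[Si](C)(C)C(C)(C)C)c(O[Si](C)(C)C(C)(C)C)c1 | intermediate
11 | 3,4-bis(TBS-oxy)benzoic acid | OC(=O)c1ccc(O[Si](C)(C)C(C)(C)C)c(O[Si](C)(C)C(C)(C)C)c1 | intermediate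
12 | primary aroyl ester of diol 8 | COc1cc([C@@H](O)[C@H](COC(=O)c2ccc(O[Si](C)(C)C(C)(C)C)c(O[Si](C)(C)C(C)(C)C)c2)CC=C)cc(OC)c1O[Si](C)(C)C(C)(C)C | intermediate
13 | γ-hydroxy aldehyde (not isolated) | COc1cc([C@@H](O)[C@H](COC(=O)c2ccc(O[Si](C)(C)C(C)(C)C)c(O[Si](C)(C)C(C)(C)C)c2)CC=O)cc(OC)c1O[Si](C)(C)C(C)(C)C | intermediate
14 | cis-2,3-disubstituted lactol (anomers) | COc1cc([C@H]2OC(O)C[C@H]2COC(=O)c3ccc(O[Si](C)(C)C(C)(C)C)c(O[Si](C)(C)C(C)(C)C)c3)cc(OC)c1O[Si](C)(C)C(C)(C)C | intermediate
15 | cis-lactone aroyl ester | COc1cc([C@H]2OC(=O)C[C@H]2COC(=O)c3ccc(O[Si](C)(C)C(C)(C)C)c(O[Si](C)(C)C(C)(C)C)c3)cc(OC)c1O[Si](C)(C)C(C)(C)C | intermediate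
16 | lithium alkoxide of the bicyclic hemiketal, the tetrahedral adduct (not isolated) | [Li+].COc1cc([C@H]2OC(=O)[C@@H]3[C@H]2COC3([O-])c4ccc(O[Si](C)(C)C(C)(C)C)c(O[Si](C)(C)C(C)(C)C)c4)cc(OC)c1O[Si](C)(C)C(C)(C)C | intermediate
17 | 3-aroyl-4-(hydroxymethyl)-5-aryl lactone, C-6a epimers | COc1cc([C@H]2OC(=O)C(C(=O)c3ccc(O[Si](C)(C)C(C)(C)C)c(O[Si](C)(C)C(C)(C)C)c3)[C@H]2CO)cc(OC)c1O[Si](C)(C)C(C)(C)C | intermediate
18 | cis-fused bicyclic hemiketal, anomers (not isolated) | COc1cc([C@H]2OC(=O)[C@@H]3[C@H]2COC3(O)c4ccc(O[Si](C)(C)C(C)(C)C)c(O[Si](C)(C)C(C)(C)C)c4)cc(OC)c1O[Si](C)(C)C(C)(C)C | intermediate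
19 | cis-fused C-6 oxocarbenium triflate (not isolated) | COc1cc([C@H]2OC(=O)[C@@H]3[C@H]2C[O+]=C3c4ccc(O[Si](C)(C)C(C)(C)C)c(O[Si](C)(C)C(C)(C)C)c4)cc(OC)c1O[Si](C)(C)C(C)(C)C.[O-]S(=O)(=O)C(F)(F)F | intermediate
20 | tris-TBS endo,endo-furofuranone (3S,3aS,6S,6aR) | COc1cc([C@H]2OC(=O)[C@@H]3[C@H]2CO[C@@H]3c4ccc(O[Si](C)(C)C(C)(C)C)c(O[Si](C)(C)C(C)(C)C)c4)cc(OC)c1O[Si](C)(C)C(C)(C)C | intermediate
21 | CNP0224550.1 | COc1cc([C@H]2OC(=O)[C@@H]3[C@H]2CO[C@@H]3c2ccc(O)c(O)c2)cc(OC)c1O | target

**Step count**
Total steps: 11. Longest linear sequence: 9 (steps 1, 3, 4, 6, 7, 8, 9, 10, 11 from syringaldehyde; the same length from the auxiliary through step 2).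

**Steps most likely to fail**

Step 10 (key step). Proton loss from the cation may outrun hydride capture, so that material rests at the conjugated enol ether stage. Acid-induced ionisation of the benzylic C-3–O-2 or C-6–O-5 bond may also cause over-reduction or endo-to-exo epimerisation.

The fallback replaces ionic hydride delivery by heterogeneous syn-hydrogenation. Setting out from 17, cyclodehydration (PPTS, 4 Å MS, benzene, 50 °C) would give the bicyclic push–pull enol ether F1. Its tetrasubstituted C-6=C-6a bond should take up H2 (Rh/Al2O3, EtOAc, pressure) from the convex face opposite the C-3 aryl group. This places H-6 and H-6a cis to H-3a and comes back to the route at 20.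

Step 9. Three processes may compete with acyl transfer: silyl migration from the aryl ethers to the liberated alkoxide, attack of that alkoxide on the lactone carbonyl (translactonisation), and enolate displacement of the carboxylate at C-4.

The fallback brings the aroyl group in by an intermolecular crossed Claisen acylation with O-5 masked.
- Setting out from 8, selective silylation of the primary hydroxyl (TESCl, imidazole, CH2Cl2, −20 °C) would give the mono-TES ether F2.
- Lemieux–Johnson cleavage would give the lactol F3, and Ley–Griffith oxidation the cis-lactone F4.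
- Acid 11 is activated with CDI as the acyl imidazole F5.
- The lithium enolate of F4 (LiHMDS, 2.2 equiv, THF, −78 °C) is acylated with F5 to the TES-protected β-keto lactone F6 (C-6a epimers).
- F6 enters the conditions of step 10 directly, since a silyl ether and a ketone undergo the same reductive etherification, and the route is rejoined at 20.

Step 3. Addition to the electron-rich, hindered aldehyde may be sluggish, retro-aldol equilibration may occur, and anti/syn or facial selectivity may be poor.

The fallback sets C-3 by catalytic asymmetric reduction and C-3a by chelate-controlled alkylation.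
- Setting out from 2, Roskamp homologation (ethyl diazoacetate, SnCl2, CH2Cl2) would give the β-keto ester F7.
- Noyori transfer hydrogenation (RuCl[(S,S)-TsDPEN](p-cymene), HCO2H/Et3N) would give the (S)-β-hydroxy ester F8.
- Fráter–Seebach allylation of its dianion (LDA, 2.2 equiv; allyl bromide, THF, −78 → −20 °C) would give the anti-(2R,3S) ester F9.
- LiBH4 reduction comes back to the route at 8.

**Further compounds**
F1 | step 10 | (3S,3aS)-6-[3,4-bis(TBS-oxy)phenyl]-3-[4-(TBS-oxy)-3,5-dimethoxyphenyl]-3a,4-dihydro-1H,3H-furo[3,4-c]furan-1-one | COc1cc([C@H]2OC(=O)C=3[C@H]2COC=3c4ccc(O[Si](C)(C)C(C)(C)C)c(O[Si](C)(C)C(C)(C)C)c4)cc(OC)c1O[Si](C)(C)C(C)(C)C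
F2 | step 9 | (1S,2S)-1-[4-(TBS-oxy)-3,5-dimethoxyphenyl]-2-[(triethylsilyloxy)methyl]pent-4-en-1-ol | COc1cc([C@@H](O)[C@H](CO[Si](CC)(CC)CC)CC=C)cc(OC)c1O[Si](C)(C)C(C)(C)C
F3 | step 9 | (4S,5S)-5-[4-(TBS-oxy)-3,5-dimethoxyphenyl]-4-[(triethylsilyloxy)methyl]oxolan-2-ol (anomers) | COc1cc([C@H]2OC(O)C[C@H]2CO[Si](CC)(CC)CC)cc(OC)c1O[Si](C)(C)C(C)(C)C
F4 | step 9 | (4S,5S)-5-[4-(TBS-oxy)-3,5-dimethoxyphenyl]-4-[(triethylsilyloxy)methyl]oxolan-2-one | COc1cc([C@H]2OC(=O)C[C@H]2CO[Si](CC)(CC)CC)cc(OC)c1O[Si](C)(C)C(C)(C)C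
F5 | step 9 | 1-[3,4-bis(TBS-oxy)benzoyl]imidazole | O=C(c1ccc(O[Si](C)(C)C(C)(C)C)c(O[Si](C)(C)C(C)(C)C)c1)n1ccnc1
F6 | step 9 | (4S,5S)-3-[3,4-bis(TBS-oxy)benzoyl]-5-[4-(TBS-oxy)-3,5-dimethoxyphenyl]-4-[(triethylsilyloxy)methyl]oxolan-2-one (C-6a epimers) | COc1cc([C@H]2OC(=O)C(C(=O)c3ccc(O[Si](C)(C)C(C)(C)C)c(O[Si](C)(C)C(C)(C)C)c3)[C@H]2CO[Si](CC)(CC)CC)cc(OC)c1O[Si](C)(C)C(C)(C)C
F7 | step 3 | ethyl 3-[4-(TBS-oxy)-3,5-dimethoxyphenyl]-3-oxopropanoate | CCOC(=O)CC(=O)c1cc(OC)c(O[Si](C)(C)C(C)(C)C)c(OC)c1
F8 | step 3 | ethyl (S)-3-[4-(TBS-oxy)-3,5-dimethoxyphenyl]-3-hydroxypropanoate | COc1cc([C@@H](O)CC(=O)OCC)cc(OC)c1O[Si](C)(C)C(C)(C)C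
F9 | step 3 | ethyl (2R)-2-{(S)-[4-(TBS-oxy)-3,5-dimethoxyphenyl](hydroxy)methyl}pent-4-enoate | COc1cc([C@@H](O)[C@H](C(=O)OCC)CC=C)cc(OC)c1O[Si](C)(C)C(C)(C)C
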